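## Structural features

The target 14 is a 2,3-dihydro-1,4-benzodioxine: the dioxane ring B is fused to the benzene ring A and carries a 4-hydroxy-3,5-dimethoxyphenyl group (ring C) on C2. Numbering used throughout: O1, C2 (aryl), C3 (methyl), O4, C4a, C5 (methoxy), C6, C7 ((E)-propenyl), C8, C8a. The only stereocentres, C2 and C3, are neighbours, both R, with aryl and methyl trans (both equatorial on the half-chair of ring B). Three groups are fragile. The electron-rich (E)-propenyl styrene is easily oxidised and can lose its geometry. The benzylic C2–O1 ether stands para to a free phenol, so ring B can open to a para-quinone methide and C2 can epimerise. The acyclic precursors contain an enolisable α-aryloxy carbonyl centre. The real difficulty is the regiochemistry of ring A (methoxy beside O4 and not beside O1) combined with the absolute trans configuration. The key step exploits the fact that ring A is a syringyl ring alkylated on its phenolic oxygen (O4), with O1 on C8a where a second methoxy group would otherwise sit. Putting methoxy back on C8a gives a 2,6-dimethoxyphenyl ether whose two methoxy-bearing carbons (C5 and C8a) are homotopic, so the C2 hydroxyl can close ring B by displacing either one.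

## Logic of the disconnections

14 to 13: the acyl–oxygen bond of the ring C phenol ester is cut. The free phenol is released last because, once free, it makes the C2–O1 bond ionisable. The gain is an electron-poor, non-ionisable ring C in every earlier step. The demand is a cleavage that does not hold the product phenoxide in hot base.

13 to 12: the side-chain C=C bond on C7 is cut. A styrene would be oxidised before ring A in the photochemical step and must come afterwards. The gain is an aldehyde. The demand is an (E)-selective ethylidenation.

12 to 11: the two C–O bonds of the acetal on the C7 carbon are cut (functional-group change only). The sp3 acetal protects the carbonyl from organomagnesium and hydride reagents and keeps ring A electron-rich. The demand is a hydrolysis that leaves C2–O1 intact.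

11 to 10: O1–C8a is cut and methoxy is restored on C8a. This opens ring B to an acyclic threo aryloxy alcohol whose ring A is symmetric, so the regiochemical problem vanishes and both aromatic halves become syringyl-type pieces. The demand is a substitution of an unactivated aryl methyl ether by a tethered alcohol, selective for ring A and for C8a over C4a, without breaking the C2–C3 bond.

10 to 9: the C2–H bond is cut. Only C3 then needs an external source of chirality, and C2 is set by 1,2-induction. The demand is Felkin–Anh selectivity and no enolisation of the ketone.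

9 to 5 and 8: the bond between C2 and the ipso carbon of ring C is cut. This is the convergent cut into two fragments of similar size. The demand is a single addition of an aryl nucleophile that tolerates the ester on ring C.

8 to 7 to 6: the carbon–magnesium bond is traced to a carbon–bromine bond and the pivaloyl–oxygen bond is cut. The protecting group goes on before the organometallic step. The demand is halogen–metal exchange in the presence of a hindered aryl ester.

5 to 4 to 3: the amide C–N bond and then the acetal C–O bonds are cut. Both are functional-group changes that prepare the ester for a single aryl addition. The demand is that the α-aryloxy centre is not epimerised.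

3 to 1 and 2: O4–C3 is cut. The chiral pool then supplies C3, its methyl group and the carbon that becomes C2. The demand is a clean SN2 inversion with a phenol flanked by two methoxy groups.

## Other disconnections considered

Alternative 1: The cut is O4–C3, together with a C–H bond of the C3 methyl group. The precursor would be the (S)-allylic aryl ether A1, with O1–C2 in place and the C4a hydroxyl free. A salen complex of divalent cobalt, a silane and an N-fluoropyridinium oxidant would transfer a hydrogen atom to the terminal CH2. The C3 radical would be oxidised through an alkylcobalt species, and the C4a phenol would close ring B to give A2.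
- In favour: Markovnikov hydroalkoxylation of alkenes by tethered phenols is an established reaction type, so this key step is better precedented than the chosen one. It makes the methyl group and a stereocentre in the ring-forming event. A2 is the same compound as 12, so the last two steps would be shared.
- Against: C3 would be set only by induction from C2, with no assurance of trans. The C3 radical is β to an aryloxy group and could expel the ring A phenoxyl radical. A 1,2-hydride shift from C2 to the C3 cation equivalent would give an oxocarbenium ion stabilised by O1 and ring C, which the phenol would trap as a five-membered benzodioxole ketal. The silane and cobalt hydride may attack the aldehyde. A1 also needs an enantioselective allylic etherification and prior differentiation of the two catechol oxygens of ring A.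
- Comparison: on structure, both plans close ring B with one C–O bond, but the chosen plan enters the cyclisation with both stereocentres fixed. On mechanism, the alternative has the better precedent and the chosen plan has fewer radical and cationic escape routes. On step economy the two are about equal.

Alternative 2: The cut removes both aryl–oxygen bonds, O1–C8a and O4–C4a. Fluoride would release the aryne from the silyl triflate A3, and the s-cis form of diketone A4 would add across it through both carbonyl oxygens to give the achiral benzodioxine A5.
- In favour: it is the most convergent plan. Two bonds and the ring form in one step from two fragments, and no stereocentre has to survive organometallic steps. On convergence and on step count up to the ring system it is the better plan.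
- Against: A5 has a tetrasubstituted C2=C3 enediol ether, and both stereocentres must then be made by reduction. Catalytic hydrogenation adds syn and would lead to the cis isomer, and a trans-selective, enantioselective reduction of this bond type is not routine. The methoxy group of the aryne steers the first nucleophile to the future C8a, but nothing strongly distinguishes the two carbonyl oxygens of A4, so the regioisomer with methoxy beside O1 should compete. Open-chain 1,2-diketones prefer the s-trans geometry, and arynes have other paths with carbonyl groups.
- Comparison: on structure, the alternative wins on convergence, while the chosen plan gets regiochemistry from symmetry and configuration from the chiral pool. On mechanism, both key steps stretch precedent and neither has the edge. On step economy, the early advantage of the alternative would be lost in the stereochemical repair.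

Alternative 3: The cut is O1–C2. Two-electron anodic oxidation of the free syringyl phenol (ring C) of A6, with loss of the benzylic proton, would give a para-quinone methide at C2. The C8a hydroxyl of ring A would add to it and give A7 with the ring C phenol already free.
- In favour: oxidative quinone methide cyclisation to benzodioxanes is well precedented, better than the chosen key step. Ring C needs no protecting group and no final deprotection. The hydroxyl para to the formyl group of ring A is the more acidic, which helps to differentiate the two ring A oxygens. On step economy it is the better plan, by perhaps three steps.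
- Against: C2 is created in the ring closure, so its configuration rests on the preference for the trans-diequatorial product. A7 still carries the oxidisable syringyl phenol and could be re-oxidised to a quinone methide at C2, which would reopen ring B or add solvent. The solvent also competes for the first quinone methide.
- Comparison: on structure, it is the same ring closed at the other benzylic C–O bond, but the chosen plan never breaks O1–C2 and keeps ring C acylated, so C2 cannot scramble. On mechanism, the alternative is a stoichiometric two-electron oxidation at ring C, while the chosen step is a catalytic, redox-neutral one-electron process at ring A that does not expose the product to an oxidant. On precedent and step count the alternative is ahead.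

Key step: step 7

Remark on the configurations: the descriptors were re-derived from the SMILES strings. Alcohol 10 is the threo (1R,2R) isomer, and it maps onto the trans (2R,3R) benzodioxane of 11 to 14 without any change at either centre. No structural correction was needed.

Remark on the design: three choices were made within the fixed disconnection.
- Ring C is carried as a pivalate. An arenesulfonate was set aside because its removal needs hot alkali at the end, under which the free para-hydroxybenzyl ether can open to a quinone methide and epimerise C2.
- The photocatalyst is the N-phenyl, di-tert-butyl acridinium salt, because N-methyl acridinium salts are prone to attack by oxygen nucleophiles.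
- C4a is recognised as a second carbon within reach of the hydroxyl, and the site selectivity is argued on orbital grounds in step 7.

Assumption: the acridinium salt, 5-(ethylsulfonyl)-1-phenyl-1H-tetrazole and 1,2-bis(trimethylsilyloxy)ethane are purchased reagents.

## Steps

Step 1
Reactants: 1 syringaldehyde; 2 ethyl (S)-lactate
Product: 3 ethyl (2R)-2-(4-formyl-2,6-dimethoxyphenoxy)propanoate
Conditions: PPh3, DIAD, THF, 0 °C → rt
Reagents that add atoms: none
Why: Mitsunobu etherification; the acidic para-formyl phenol displaces the oxyphosphonium of the lactate by SN2, so the S centre is inverted to the R centre that becomes C3. Lactate esters are standard Mitsunobu electrophiles and should not racemise under these neutral conditions.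

Step 2
Reactants: 3 ethyl (2R)-2-(4-formyl-2,6-dimethoxyphenoxy)propanoate
Product: 4 ethyl (2R)-2-[4-(1,3-dioxolan-2-yl)-2,6-dimethoxyphenoxy]propanoate
Conditions: (Me3SiOCH2)2, Me3SiOTf (cat.), CH2Cl2, −78 → −20 °C; then pyridine
Reagents that add atoms: 1,2-bis(trimethylsilyloxy)ethane, C[Si](C)(C)OCCO[Si](C)(C)C
Why: Noyori acetalisation under aprotic conditions; no free diol or strong protic acid is present, which avoids transesterification and epimerisation of the ester. The acetal shields the carbonyl from the later organomagnesium and hydride reagents and keeps ring A electron-rich for step 7.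

Step 3
Reactants: 4 ethyl (2R)-2-[4-(1,3-dioxolan-2-yl)-2,6-dimethoxyphenoxy]propanoate
Product: 5 (2R)-2-[4-(1,3-dioxolan-2-yl)-2,6-dimethoxyphenoxy]-N-methoxy-N-methylpropanamide
Conditions: MeNH(OMe)·HCl, i-PrMgCl, THF, −20 → 0 °C
Reagents that add atoms: N,O-dimethylhydroxylamine hydrochloride, CNOC.Cl
Why: Weinreb amide formation by aminolysis of the ester with the chloromagnesium amide made in the flask; this amide is a weak base and is consumed as it forms, so the α-aryloxy centre should hold.

Step 4
Reactants: 6 4-bromo-2,6-dimethoxyphenol
Product: 7 4-bromo-2,6-dimethoxyphenyl 2,2-dimethylpropanoate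
Conditions: t-BuCOCl, Et3N, DMAP (cat.), CH2Cl2, 0 °C → rt
Reagents that add atoms: pivaloyl chloride, CC(C)(C)C(=O)Cl
Why: DMAP-catalysed acylation of the phenol; the pivalate has no α-hydrogen, is shielded by the tert-butyl group and both methoxy groups, and makes ring C electron-poor.

Step 5
Reactants: 7 4-bromo-2,6-dimethoxyphenyl 2,2-dimethylpropanoate; 5 (2R)-2-[4-(1,3-dioxolan-2-yl)-2,6-dimethoxyphenoxy]-N-methoxy-N-methylpropanamide
Product: 9 4-{(2R)-2-[4-(1,3-dioxolan-2-yl)-2,6-dimethoxyphenoxy]propanoyl}-2,6-dimethoxyphenyl 2,2-dimethylpropanoate, via arylmagnesium chloride 8 (not isolated)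
Conditions: i-PrMgCl·LiCl (slightly less than 7), THF, 0 °C → rt; then 5, −20 → 0 °C; cold aq. NH4Cl
Reagents that add atoms: none
Why: Bromine–magnesium exchange (helped by the meta-methoxy and para-acyloxy groups) followed by Weinreb ketone synthesis; the five-membered N-methoxy magnesium chelate holds the tetrahedral adduct until the quench, so only one aryl group is delivered. The enolisable ketone appears only in the cold buffered work-up, and the doubly shielded pivalate and the acetal should be inert to the aryl Grignard reagent.

Step 6
Reactants: 9 4-{(2R)-2-[4-(1,3-dioxolan-2-yl)-2,6-dimethoxyphenoxy]propanoyl}-2,6-dimethoxyphenyl 2,2-dimethylpropanoate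
Product: 10 4-{(1R,2R)-2-[4-(1,3-dioxolan-2-yl)-2,6-dimethoxyphenoxy]-1-hydroxypropyl}-2,6-dimethoxyphenyl 2,2-dimethylpropanoate
Conditions: LiBH(s-Bu)3, THF, −78 °C; then NaBO3·4H2O, H2O, 0 °C → rt
Reagents that add atoms: none
Why: Felkin–Anh (polar) 1,2-induction; with a bulky, poorly chelating hydride the aryloxy group lies anti to the incoming hydride, which passes the hydrogen of the neighbouring centre and should give the threo (1R,2R) alcohol. The new centre (C2 of the target) is therefore set by the lactate-derived centre.

Step 7
Reactants: 10 4-{(1R,2R)-2-[4-(1,3-dioxolan-2-yl)-2,6-dimethoxyphenoxy]-1-hydroxypropyl}-2,6-dimethoxyphenyl 2,2-dimethylpropanoate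
Product: 11 4-[(2R,3R)-7-(1,3-dioxolan-2-yl)-5-methoxy-3-methyl-2,3-dihydro-1,4-benzodioxin-2-yl]-2,6-dimethoxyphenyl 2,2-dimethylpropanoate
Conditions: 3,6-di-tert-butyl-9-mesityl-10-phenylacridinium tetrafluoroborate (5 mol%), 2,6-di-tert-butyl-4-methylpyridine (20 mol%), ClCH2CH2Cl/(CF3)2CHOH 9:1 (0.02 M), 4 Å MS, 450 nm LEDs, N2, 25 °C
Reagents that add atoms: none
Why: Proposed new method: the photo-excited acridinium takes one electron from ring A of 10, the more electron-rich arene (three alkoxy groups, against two alkoxy and one acyloxy group on ring C), and the tethered secondary hydroxyl adds to a methoxy-bearing carbon of the radical cation; after proton loss to the pyridine base the acridinyl radical returns the electron and the anionic σ-adduct expels methoxide, so the substitution is redox-neutral and needs no terminal oxidant. The closest known reaction type is cation-radical-accelerated nucleophilic aromatic substitution of methoxyarenes by external azoles and amines under acridinium photoredox catalysis; a tethered aliphatic alcohol as the nucleophile is the unproven element. Ring B closes by a fused 6-exo-trig ipso attack of the future O1 on the future C8a, through a half-chair transition state that places aryl and methyl equatorial. No stereocentre is created: neither C2–O1 nor C3–O4 is broken, so threo 10 can only give trans 11. Chemoselectivity between the arenes is needed and rests on the lower oxidation potential of ring A, kept electron-rich by the sp3 acetal, and on the acyloxy group of ring C. Site selectivity is needed among three oxygen-bearing carbons: the two methoxy carbons are homotopic and give the same product, while C4a, the only other carbon in reach (five-membered spiro attack followed by aryl migration), should lie on a node of the SOMO because the crowded O4 is twisted out of conjugation. The same twist and the electron-poor ring C are relied on to slow scission of the C2–C3 bond, and the methanol set free can only re-add degenerately at C5.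

Step 8
Reactants: 11 4-[(2R,3R)-7-(1,3-dioxolan-2-yl)-5-methoxy-3-methyl-2,3-dihydro-1,4-benzodioxin-2-yl]-2,6-dimethoxyphenyl 2,2-dimethylpropanoate
Product: 12 4-[(2R,3R)-7-formyl-5-methoxy-3-methyl-2,3-dihydro-1,4-benzodioxin-2-yl]-2,6-dimethoxyphenyl 2,2-dimethylpropanoate
Conditions: 1 M HCl, THF, rt
Reagents that add atoms: water, O
Why: Acid-catalysed acetal hydrolysis; because ring C is acylated the benzylic C2–O1 bond should not ionise, so the trans configuration is kept and the hindered pivalate survives dilute acid.

Step 9
Reactants: 12 4-[(2R,3R)-7-formyl-5-methoxy-3-methyl-2,3-dihydro-1,4-benzodioxin-2-yl]-2,6-dimethoxyphenyl 2,2-dimethylpropanoate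
Product: 13 4-{(2R,3R)-5-methoxy-3-methyl-7-[(1E)-prop-1-en-1-yl]-2,3-dihydro-1,4-benzodioxin-2-yl}-2,6-dimethoxyphenyl 2,2-dimethylpropanoate
Conditions: 5-(ethylsulfonyl)-1-phenyl-1H-tetrazole, KN(SiMe3)2, DME, −60 °C → rt
Reagents that add atoms: 5-(ethylsulfonyl)-1-phenyl-1H-tetrazole, CCS(=O)(=O)c1nnnn1-c1ccccc1
Why: Julia–Kocienski olefination; the metallated sulfone adds to the aldehyde, the tetrazole migrates to oxygen (Smiles step), and loss of SO2 and tetrazolate should favour the (E)-alkene for an alkyl sulfone with an aromatic aldehyde. The low temperature protects the hindered pivalate from the base.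

Step 10
Reactants: 13 4-{(2R,3R)-5-methoxy-3-methyl-7-[(1E)-prop-1-en-1-yl]-2,3-dihydro-1,4-benzodioxin-2-yl}-2,6-dimethoxyphenyl 2,2-dimethylpropanoate
Product: 14 4-{(2R,3R)-5-methoxy-3-methyl-7-[(1E)-prop-1-en-1-yl]-2,3-dihydro-1,4-benzodioxin-2-yl}-2,6-dimethoxyphenol
Conditions: i-Bu2AlH (2.5 equiv), CH2Cl2, −78 °C; then aq. KNaC4H4O6 (potassium sodium tartrate)
Reagents that add atoms: none
Why: Reductive cleavage of the aryl ester by hydride at low temperature (the pivaloyl group leaves as neopentyl alcohol); the phenoxide is never held in hot base, so ring B cannot reopen through a quinone methide, and the styrene and the ethers are inert to the aluminium hydride.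

## Compound list

1 | syringaldehyde (4-hydroxy-3,5-dimethoxybenzaldehyde) | COc1cc(C=O)cc(OC)c1O | starting material
2 | ethyl (S)-lactate (ethyl (2S)-2-hydroxypropanoate) | CCOC(=O)[C@H](C)O | starting material
3 | ethyl (2R)-2-(4-formyl-2,6-dimethoxyphenoxy)propanoate | CCOC(=O)[C@@H](C)Oc1c(OC)cc(C=O)cc1OC | intermediate
4 | ethyl (2R)-2-[4-(1,3-dioxolan-2-yl)-2,6-dimethoxyphenoxy]propanoate | CCOC(=O)[C@@H](C)Oc1c(OC)cc(C2OCCO2)cc1OC | intermediate
5 | (2R)-2-[4-(1,3-dioxolan-2-yl)-2,6-dimethoxyphenoxy]-N-methoxy-N-methylpropanamide | CON(C)C(=O)[C@@H](C)Oc1c(OC)cc(C2OCCO2)cc1OC | intermediate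
6 | 4-bromo-2,6-dimethoxyphenol | COc1cc(Br)cc(OC)c1O | starting material
7 | 4-bromo-2,6-dimethoxyphenyl 2,2-dimethylpropanoate | COc1cc(Br)cc(OC)c1OC(=O)C(C)(C)C | intermediate
8 | [3,5-dimethoxy-4-(pivaloyloxy)phenyl]magnesium chloride (LiCl complex, not isolated) | COc1cc([Mg]Cl)cc(OC)c1OC(=O)C(C)(C)C | intermediate
9 | 4-{(2R)-2-[4-(1,3-dioxolan-2-yl)-2,6-dimethoxyphenoxy]propanoyl}-2,6-dimethoxyphenyl 2,2-dimethylpropanoate | O=C(c1cc(OC)c(OC(=O)C(C)(C)C)c(OC)c1)[C@@H](C)Oc1c(OC)cc(C2OCCO2)cc1OC | intermediate
10 | 4-{(1R,2R)-2-[4-(1,3-dioxolan-2-yl)-2,6-dimethoxyphenoxy]-1-hydroxypropyl}-2,6-dimethoxyphenyl 2,2-dimethylpropanoate | O[C@H](c1cc(OC)c(OC(=O)C(C)(C)C)c(OC)c1)[C@@H](C)Oc1c(OC)cc(C2OCCO2)cc1OC | intermediate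
11 | 4-[(2R,3R)-7-(1,3-dioxolan-2-yl)-5-methoxy-3-methyl-2,3-dihydro-1,4-benzodioxin-2-yl]-2,6-dimethoxyphenyl 2,2-dimethylpropanoate | O1CCOC1c1cc(OC)c2c(c1)O[C@H](c1cc(OC)c(OC(=O)C(C)(C)C)c(OC)c1)[C@@H](C)O2 | intermediate
12 | 4-[(2R,3R)-7-formyl-5-methoxy-3-methyl-2,3-dihydro-1,4-benzodioxin-2-yl]-2,6-dimethoxyphenyl 2,2-dimethylpropanoate | O=Cc1cc(OC)c2c(c1)O[C@H](c1cc(OC)c(OC(=O)C(C)(C)C)c(OC)c1)[C@@H](C)O2 | intermediate
13 | 4-{(2R,3R)-5-methoxy-3-methyl-7-[(1E)-prop-1-en-1-yl]-2,3-dihydro-1,4-benzodioxin-2-yl}-2,6-dimethoxyphenyl 2,2-dimethylpropanoate | C/C=C/c1cc(OC)c2c(c1)O[C@H](c1cc(OC)c(OC(=O)C(C)(C)C)c(OC)c1)[C@@H](C)O2 | intermediate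
14 | 4-{(2R,3R)-5-methoxy-3-methyl-7-[(1E)-prop-1-en-1-yl]-2,3-dihydro-1,4-benzodioxin-2-yl}-2,6-dimethoxyphenol | C/C=C/c1cc(OC)c2c(c1)O[C@H](c1cc(OC)c(O)c(OC)c1)[C@@H](C)O2 | target

## Step count and least certain steps

Total: 10 steps. Longest linear sequence: 9 steps (1 → 3 → 4 → 5 → 9 → 10 → 11 → 12 → 13 → 14); the ring C branch (6 → 7) joins at step 5.

**Step 7 (key step).** Three things are most likely to go wrong.
- The C2–C3 bond may break in the radical cation, because β-aryloxy alcohols are known to fragment on one-electron oxidation.
- The hydroxyl may attack C4a, giving a spiro intermediate and migration of ring A from O4 to O1.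
- The cyclisation may simply be too slow, so that back electron transfer returns 10. Product 11 may also bind the catalyst, since its ring A should be easier to oxidise once both oxygens are held in the ring plane.

The fallback forms the same O1–C8a bond by a known palladium-catalysed intramolecular etherification of an aryl bromide, so the regiochemistry comes from the position of the bromine and not from symmetry. It sets out from 2 (and uses 8 from step 5) and returns at 11. Mitsunobu reaction of 2 with 3-bromo-4-hydroxy-5-methoxybenzaldehyde F1 gives ethyl (2R)-2-(2-bromo-4-formyl-6-methoxyphenoxy)propanoate F2. Acetalisation as in step 2 gives ethyl (2R)-2-[2-bromo-4-(1,3-dioxolan-2-yl)-6-methoxyphenoxy]propanoate F3. Aminolysis as in step 3 gives (2R)-2-[2-bromo-4-(1,3-dioxolan-2-yl)-6-methoxyphenoxy]-N-methoxy-N-methylpropanamide F4. Addition of 8 as in step 5 gives 4-{(2R)-2-[2-bromo-4-(1,3-dioxolan-2-yl)-6-methoxyphenoxy]propanoyl}-2,6-dimethoxyphenyl 2,2-dimethylpropanoate F5. Reduction as in step 6 gives 4-{(1R,2R)-2-[2-bromo-4-(1,3-dioxolan-2-yl)-6-methoxyphenoxy]-1-hydroxypropyl}-2,6-dimethoxyphenyl 2,2-dimethylpropanoate F6. Pd(OAc)2, racemic 2-(di-tert-butylphosphino)-1,1'-binaphthyl and K3PO4 in toluene at 70 °C then close ring B with retention at both centres to give 11.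

**Step 6.** Facial selectivity may be poor if lithium chelation between the carbonyl and the aryloxy or methoxy oxygens competes with the Felkin–Anh pathway, and the basic hydride may enolise the ketone and erode the lactate-derived centre. The fallback sets out from 9 and returns at 10. Chelation-controlled reduction with Zn(BH4)2 in Et2O should give the erythro alcohol 4-{(1S,2R)-2-[4-(1,3-dioxolan-2-yl)-2,6-dimethoxyphenoxy]-1-hydroxypropyl}-2,6-dimethoxyphenyl 2,2-dimethylpropanoate F7. Mitsunobu inversion with chloroacetic acid gives (1R,2R)-2-[4-(1,3-dioxolan-2-yl)-2,6-dimethoxyphenoxy]-1-[3,5-dimethoxy-4-(pivaloyloxy)phenyl]propyl chloroacetate F8. Brief treatment with K2CO3 in methanol at 0 °C removes the chloroacetate, leaves the hindered pivalate and gives 10.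

**Step 5.** Loss of configuration at the α-aryloxy ketone by enolisation during quench and purification is the main risk. Incomplete halogen–magnesium exchange would also leave i-PrMgCl free to attack 5. The fallback avoids the ketone altogether. It sets out from 4 and returns at 10. Reduction with i-Bu2AlH at −78 °C gives (2R)-2-[4-(1,3-dioxolan-2-yl)-2,6-dimethoxyphenoxy]propanal F9, which is used crude. Addition of 8 in the presence of MgBr2·OEt2 in CH2Cl2 at −78 °C, under Cram chelation control, should give the threo alcohol 10 directly.

**Step 9.** Incomplete (E)-selectivity is the risk, and the geometric isomers would be hard to separate. The fallback sets out from 12 and returns at 13. EtMgBr in THF at −78 °C gives 4-[(2R,3R)-7-(1-hydroxypropyl)-5-methoxy-3-methyl-2,3-dihydro-1,4-benzodioxin-2-yl]-2,6-dimethoxyphenyl 2,2-dimethylpropanoate F10 as a mixture of carbinol epimers. Dehydration with catalytic p-toluenesulfonic acid in dilute toluene at 60 °C passes through the benzylic cation stabilised by the para oxygen O4 and should give the thermodynamically preferred (E)-alkene 13.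

**Step 1.** The redox condensation may be sluggish with a phenol flanked by two methoxy groups, which would let elimination of the activated lactate or alkylation of the hydrazide take over. The fallback sets out from 2 and returns at 3. Tf2O and 2,6-lutidine in CH2Cl2 at −40 °C give ethyl (2S)-2-{[(trifluoromethyl)sulfonyl]oxy}propanoate F11. The potassium phenoxide of 1 (K2CO3, MeCN, 0 °C) displaces the triflate by SN2 with inversion to give 3.

## Further compounds

F1 | step 7 | 3-bromo-4-hydroxy-5-methoxybenzaldehyde | COc1cc(C=O)cc(Br)c1O
F2 | step 7 | ethyl (2R)-2-(2-bromo-4-formyl-6-methoxyphenoxy)propanoate | CCOC(=O)[C@@H](C)Oc1c(Br)cc(C=O)cc1OC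
F3 | step 7 | ethyl (2R)-2-[2-bromo-4-(1,3-dioxolan-2-yl)-6-methoxyphenoxy]propanoate | CCOC(=O)[C@@H](C)Oc1c(Br)cc(C2OCCO2)cc1OC
F4 | step 7 | (2R)-2-[2-bromo-4-(1,3-dioxolan-2-yl)-6-methoxyphenoxy]-N-methoxy-N-methylpropanamide | CON(C)C(=O)[C@@H](C)Oc1c(Br)cc(C2OCCO2)cc1OC
F5 | step 7 | 4-{(2R)-2-[2-bromo-4-(1,3-dioxolan-2-yl)-6-methoxyphenoxy]propanoyl}-2,6-dimethoxyphenyl 2,2-dimethylpropanoate | O=C(c1cc(OC)c(OC(=O)C(C)(C)C)c(OC)c1)[C@@H](C)Oc1c(Br)cc(C2OCCO2)cc1OC
F6 | step 7 | 4-{(1R,2R)-2-[2-bromo-4-(1,3-dioxolan-2-yl)-6-methoxyphenoxy]-1-hydroxypropyl}-2,6-dimethoxyphenyl 2,2-dimethylpropanoate | O[C@H](c1cc(OC)c(OC(=O)C(C)(C)C)c(OC)c1)[C@@H](C)Oc1c(Br)cc(C2OCCO2)cc1OC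
F7 | step 6 | 4-{(1S,2R)-2-[4-(1,3-dioxolan-2-yl)-2,6-dimethoxyphenoxy]-1-hydroxypropyl}-2,6-dimethoxyphenyl 2,2-dimethylpropanoate | O[C@@H](c1cc(OC)c(OC(=O)C(C)(C)C)c(OC)c1)[C@@H](C)Oc1c(OC)cc(C2OCCO2)cc1OC
F8 | step 6 | (1R,2R)-2-[4-(1,3-dioxolan-2-yl)-2,6-dimethoxyphenoxy]-1-[3,5-dimethoxy-4-(pivaloyloxy)phenyl]propyl chloroacetate | ClCC(=O)O[C@H](c1cc(OC)c(OC(=O)C(C)(C)C)c(OC)c1)[C@@H](C)Oc1c(OC)cc(C2OCCO2)cc1OC
F9 | step 5 | (2R)-2-[4-(1,3-dioxolan-2-yl)-2,6-dimethoxyphenoxy]propanal | O=C[C@@H](C)Oc1c(OC)cc(C2OCCO2)cc1OC
F10 | step 9 | 4-[(2R,3R)-7-(1-hydroxypropyl)-5-methoxy-3-methyl-2,3-dihydro-1,4-benzodioxin-2-yl]-2,6-dimethoxyphenyl 2,2-dimethylpropanoate (both carbinol epimers) | CCC(O)c1cc(OC)c2c(c1)O[C@H](c1cc(OC)c(OC(=O)C(C)(C)C)c(OC)c1)[C@@H](C)O2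
F11 | step 1 | ethyl (2S)-2-{[(trifluoromethyl)sulfonyl]oxy}propanoate | CCOC(=O)[C@H](C)OS(=O)(=O)C(F)(F)F
A1 | alternative 1 | 4-[(1S)-1-(5-formyl-2-hydroxy-3-methoxyphenoxy)prop-2-en-1-yl]-2,6-dimethoxyphenyl 2,2-dimethylpropanoate | O=Cc1cc(OC)c(O)c(c1)O[C@H](c1cc(OC)c(OC(=O)C(C)(C)C)c(OC)c1)C=C
A2 | alternative 1 | 4-[(2R,3R)-7-formyl-5-methoxy-3-methyl-2,3-dihydro-1,4-benzodioxin-2-yl]-2,6-dimethoxyphenyl 2,2-dimethylpropanoate (identical with 12) | O=Cc1cc(OC)c2c(c1)O[C@H](c1cc(OC)c(OC(=O)C(C)(C)C)c(OC)c1)[C@@H](C)O2
A3 | alternative 2 | 4-(1,3-dioxolan-2-yl)-2-methoxy-6-(trimethylsilyl)phenyl trifluoromethanesulfonate | COc1cc(C2OCCO2)cc([Si](C)(C)C)c1OS(=O)(=O)C(F)(F)F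
A4 | alternative 2 | 1-[4-(benzyloxy)-3,5-dimethoxyphenyl]propane-1,2-dione | CC(=O)C(=O)c1cc(OC)c(OCc2ccccc2)c(OC)c1
A5 | alternative 2 | 2-[4-(benzyloxy)-3,5-dimethoxyphenyl]-7-(1,3-dioxolan-2-yl)-5-methoxy-3-methyl-1,4-benzodioxine | CC1=C(c2cc(OC)c(OCc3ccccc3)c(OC)c2)Oc2cc(C3OCCO3)cc(OC)c2O1
A6 | alternative 3 | 3-hydroxy-4-{[(2R)-1-(4-hydroxy-3,5-dimethoxyphenyl)propan-2-yl]oxy}-5-methoxybenzaldehyde | O=Cc1cc(OC)c(O[C@H](C)Cc2cc(OC)c(O)c(OC)c2)c(O)c1
A7 | alternative 3 | (2R,3R)-2-(4-hydroxy-3,5-dimethoxyphenyl)-5-methoxy-3-methyl-2,3-dihydro-1,4-benzodioxine-7-carbaldehyde | O=Cc1cc(OC)c2c(c1)O[C@H](c1cc(OC)c(O)c(OC)c1)[C@@H](C)O2
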